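## Retrosynthetic overview

- Dictyoceratin C ⇐ the same decalin carrying an aroyl group (benzylic C=O, phenol masked). Deoxygenation comes last, so no acid or hydrogenation ever meets the exocyclic methylene.
- That aryl decalinyl ketone ⇐ an acyclic tertiary α-bromo aryl ketone by one radical cascade. Ring B closes first (C9–C10, 6-endo on an E trisubstituted alkene); ring A closes second (C5–C4, 6-exo-dig on a terminal alkyne, which becomes the C4 methylene).
- Only C8 is carried into the cascade as a stereocentre (catalytic asymmetric conjugate methylation of an aryl enone); C9, C10 and C5 follow from it.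
- Enone ⇐ aldol condensation of MOM-protected methyl 3-acetyl-4-hydroxybenzoate with (E)-4-methyldec-4-en-9-ynal; the enynal ⇐ Johnson–Claisen rearrangement on the isopropenyl Grignard adduct of hex-5-ynal.

Numbering used in the "Why" lines: decalin positions of the target (C4 bears the exocyclic methylene, C5 and C9 are quaternary, C8 carries the secondary methyl, C10 is the ring-fusion CH; ring A = C1–C5 and C10, ring B = C5–C10).

Assumption: the ligand enantiomer named in step 7 is taken to deliver the 3S ketone; if the first run shows the opposite sense, the enantiomeric ligand is used and nothing else changes.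

## Route

Step 1
Reactants: 1 hex-5-yn-1-ol
Product: 2 hex-5-ynal
Conditions: 2,2,6,6-tetramethylpiperidin-1-oxyl (10 mol %), PhI(OAc)2 (1.1 equiv), CH2Cl2, rt
Reagents that add atoms: none
Why: Oxoammonium-mediated alcohol oxidation stops at the aldehyde and leaves the terminal alkyne untouched; no stereocentre is involved.

Step 2
Reactants: 2 hex-5-ynal; 3 isopropenylmagnesium bromide
Product: 4 2-methyloct-1-en-7-yn-3-ol (racemic)
Conditions: THF, −78 → 0 °C; then H2O
Reagents that add atoms: none
Why: Grignard 1,2-addition to the aldehyde outruns deprotonation of the alkyne at −78 °C, and the carbinol centre may be racemic because it becomes sp2 in step 3.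

Step 3
Reactants: 4 2-methyloct-1-en-7-yn-3-ol; 5 triethyl orthoacetate
Product: 7 ethyl (4E)-4-methyldec-4-en-9-ynoate, via ketene acetal 6 (not isolated)
Conditions: MeC(OEt)3 (6 equiv), EtCO2H (5 mol %), 140 °C, EtOH distilled off
Reagents that add atoms: none
Why: Johnson–Claisen rearrangement through a chair with the alkynyl chain equatorial gives the E trisubstituted alkene (typically ≥97:3), whose geometry later fixes the trans ring fusion.

Step 4
Reactants: 7 ethyl (4E)-4-methyldec-4-en-9-ynoate
Product: 8 (4E)-4-methyldec-4-en-9-ynal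
Conditions: i-Bu2AlH (1.05 equiv), CH2Cl2, −78 °C; then H2O (Rochelle salt work-up)
Reagents that add atoms: none
Why: Partial ester reduction stops at the aluminium hemiacetal at −78 °C and releases the aldehyde on work-up, without touching alkene or alkyne.

Step 5
Reactants: 9 methyl 3-acetyl-4-hydroxybenzoate
Product: 10 methyl 3-acetyl-4-(methoxymethoxy)benzoate
Conditions: NaH (1.05 equiv), MOMCl (1.2 equiv), THF/DMF, 0 °C → rt
Reagents that add atoms: chloromethyl methyl ether, COCCl
Why: O-Alkylation of the phenoxide (MOM protection) prevents oxa-Michael closure to a chromanone and acyl or silyl migration in the later enolate steps.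

Step 6
Reactants: 10 methyl 3-acetyl-4-(methoxymethoxy)benzoate; 8 (4E)-4-methyldec-4-en-9-ynal
Product: 13 methyl 4-(methoxymethoxy)-3-[(2E,6E)-6-methyldodeca-2,6-dien-11-ynoyl]benzoate, via aldol adduct 11 (not isolated), via mesylate 12 (not isolated)
Conditions: LiN(SiMe3)2 (1.05 equiv), THF, −78 °C; add 8; then MsCl (1.5 equiv), Et3N (3 equiv), −78 → 0 °C
Reagents that add atoms: none
Why: Directed aldol addition of the only possible ketone enolate, then mesylation and E1cB elimination (aldol condensation), gives the E enone.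

Step 7
Reactants: 13 methyl 4-(methoxymethoxy)-3-[(2E,6E)-6-methyldodeca-2,6-dien-11-ynoyl]benzoate
Product: 15 methyl 4-(methoxymethoxy)-3-[(3S,6E)-2,3,6-trimethyldodec-6-en-11-ynoyl]benzoate (both C-2 epimers), via magnesium enolate 14 (not isolated)
Conditions: CuBr·SMe2 (5 mol %), (S)-1-[(RP)-2-(diphenylphosphino)ferrocenyl]ethyldicyclohexylphosphine (6 mol %), MeMgBr (1.3 equiv), t-BuOMe, −78 °C; then MeI (10 equiv), DMPU, −78 → 0 °C
Reagents that add atoms: methylmagnesium bromide, C[Mg]Br; iodomethane, CI
Why: Copper-catalysed asymmetric conjugate addition of the Grignard reagent sets C-3 (the future C8, S) under catalyst control, and C-methylation of the resulting enolate installs the future C9 methyl, whose configuration is irrelevant because C-2 becomes a radical in step 9.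

Step 8
Reactants: 15 methyl 4-(methoxymethoxy)-3-[(3S,6E)-2,3,6-trimethyldodec-6-en-11-ynoyl]benzoate
Product: 16 methyl 3-[(3S,6E)-2-bromo-2,3,6-trimethyldodec-6-en-11-ynoyl]-4-(methoxymethoxy)benzoate (both C-2 epimers)
Conditions: KN(SiMe3)2 (1.1 equiv), THF, −78 °C; NBS (1.2 equiv), −78 °C; then H2O
Reagents that add atoms: N-bromosuccinimide, O=C1CCC(=O)N1Br
Why: The ketone has a single enolisable position, the silazide base is too weak to metalate the alkyne, and electrophilic bromination of the enolate is far faster than attack on the alkene.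

Step 9
Reactants: 16 methyl 3-[(3S,6E)-2-bromo-2,3,6-trimethyldodec-6-en-11-ynoyl]-4-(methoxymethoxy)benzoate
Product: 17 methyl 4-(methoxymethoxy)-3-{[(1R,2S,4aS,8aR)-1,2,4a-trimethyl-5-methylidenedecahydronaphthalen-1-yl]carbonyl}benzoate
Conditions: (Me3Si)3SiH (1.2 equiv), 2,2'-azobis(2-methylpropionitrile) (0.2 equiv), PhH (0.005 M), 80 °C, slow addition over 6 h
Reagents that add atoms: none
Why: Proposed new method: bromine abstraction gives the tertiary α-keto radical at C9, which closes ring B 6-endo onto the CH end of the E alkene through a chair in which the C8–H bond lies in the plane of the enoxyl radical (allylic 1,3-strain), so the C8 methyl is equatorial, the C9 methyl axial and the aroyl group equatorial, while the E geometry puts H10 axial and anti to the C9 methyl; the tertiary C5 radical then closes ring A 6-exo-dig through the equatorial (trans-decalin) trajectory, because the axial one would force the incoming carbon syn-axial to the C9 methyl, and the vinyl radical takes hydrogen from the silane to give the exocyclic methylene; the closest known reaction types are 6-endo cyclisations of α-carbonyl radicals in Mn(OAc)3-type polyene cyclisations and reductive 6-exo-dig radical enyne cyclisations.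

Step 10
Reactants: 17 methyl 4-(methoxymethoxy)-3-{[(1R,2S,4aS,8aR)-1,2,4a-trimethyl-5-methylidenedecahydronaphthalen-1-yl]carbonyl}benzoate
Product: 18 methyl 4-hydroxy-3-{[(1R,2S,4aS,8aR)-1,2,4a-trimethyl-5-methylidenedecahydronaphthalen-1-yl]carbonyl}benzoate
Conditions: ZnBr2 (1.5 equiv), n-PrSH (3 equiv), CH2Cl2, 0 °C, 15 min
Reagents that add atoms: none
Why: Lewis-acid-assisted acetal exchange with the thiol removes the MOM group without protic acid, so the exocyclic alkene is not isomerised and no stereocentre is touched.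

Step 11
Reactants: 18 methyl 4-hydroxy-3-{[(1R,2S,4aS,8aR)-1,2,4a-trimethyl-5-methylidenedecahydronaphthalen-1-yl]carbonyl}benzoate
Product: 21 dictyoceratin C [methyl 4-hydroxy-3-{[(1R,2S,4aS,8aS)-1,2,4a-trimethyl-5-methylidenedecahydronaphthalen-1-yl]methyl}benzoate], via aryl tert-butyl carbonate 19 (not isolated), via ortho-quinone methide 20 (not isolated)
Conditions: Boc2O (1.3 equiv), 4-(dimethylamino)pyridine (10 mol %), THF, rt; then NaBH4 (4 equiv), THF–H2O, 0 °C → rt
Reagents that add atoms: none
Why: Borohydride reduces the ketone, the alkoxide takes over the Boc group and the phenoxide expels tert-butyl carbonate to give an ortho-quinone methide that accepts a second hydride at the benzylic carbon (reductive deoxygenation via an ortho-quinone methide), all under basic conditions that spare the ester, the alkene and every stereocentre.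

## Compound list

1 | hex-5-yn-1-ol | OCCCCC#C | starting material
2 | hex-5-ynal | O=CCCCC#C | intermediate
3 | isopropenylmagnesium bromide | C=C(C)[Mg]Br | starting material
4 | 2-methyloct-1-en-7-yn-3-ol (racemic) | C=C(C)C(O)CCCC#C | intermediate
5 | triethyl orthoacetate | CC(OCC)(OCC)OCC | starting material
6 | 3-[(1-ethoxyethenyl)oxy]-2-methyloct-1-en-7-yne (ketene acetal) | C=C(OCC)OC(CCCC#C)C(C)=C | intermediate (not isolated)
7 | ethyl (4E)-4-methyldec-4-en-9-ynoate | CCOC(=O)CC/C(C)=C/CCCC#C | intermediate
8 | (4E)-4-methyldec-4-en-9-ynal | O=CCC/C(C)=C/CCCC#C | intermediate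
9 | methyl 3-acetyl-4-hydroxybenzoate | CC(=O)c1cc(C(=O)OC)ccc1O | starting material
10 | methyl 3-acetyl-4-(methoxymethoxy)benzoate | CC(=O)c1cc(C(=O)OC)ccc1OCOC | intermediate
11 | methyl 3-[(6E)-3-hydroxy-6-methyldodec-6-en-11-ynoyl]-4-(methoxymethoxy)benzoate (aldol adduct, racemic carbinol) | COCOc1ccc(C(=O)OC)cc1C(=O)CC(O)CC/C(C)=C/CCCC#C | intermediate (not isolated)
12 | methyl 3-[(6E)-3-(methanesulfonyloxy)-6-methyldodec-6-en-11-ynoyl]-4-(methoxymethoxy)benzoate | COCOc1ccc(C(=O)OC)cc1C(=O)CC(OS(C)(=O)=O)CC/C(C)=C/CCCC#C | intermediate (not isolated)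
13 | methyl 4-(methoxymethoxy)-3-[(2E,6E)-6-methyldodeca-2,6-dien-11-ynoyl]benzoate | COCOc1ccc(C(=O)OC)cc1C(=O)/C=C/CC/C(C)=C/CCCC#C | intermediate
14 | bromomagnesium enolate of methyl 3-[(3S,6E)-3,6-dimethyldodec-6-en-11-ynoyl]-4-(methoxymethoxy)benzoate | COCOc1ccc(C(=O)OC)cc1C(O[Mg]Br)=C[C@@H](C)CC/C(C)=C/CCCC#C | intermediate (not isolated)
15 | methyl 4-(methoxymethoxy)-3-[(3S,6E)-2,3,6-trimethyldodec-6-en-11-ynoyl]benzoate (both C-2 epimers) | COCOc1ccc(C(=O)OC)cc1C(=O)C(C)[C@@H](C)CC/C(C)=C/CCCC#C | intermediate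
16 | methyl 3-[(3S,6E)-2-bromo-2,3,6-trimethyldodec-6-en-11-ynoyl]-4-(methoxymethoxy)benzoate (both C-2 epimers) | COCOc1ccc(C(=O)OC)cc1C(=O)C(C)(Br)[C@@H](C)CC/C(C)=C/CCCC#C | intermediate
17 | methyl 4-(methoxymethoxy)-3-{[(1R,2S,4aS,8aR)-1,2,4a-trimethyl-5-methylidenedecahydronaphthalen-1-yl]carbonyl}benzoate | C=C1CCC[C@H]2[C@](C)(C(=O)c3cc(C(=O)OC)ccc3OCOC)[C@@H](C)CC[C@]12C | intermediate
18 | methyl 4-hydroxy-3-{[(1R,2S,4aS,8aR)-1,2,4a-trimethyl-5-methylidenedecahydronaphthalen-1-yl]carbonyl}benzoate | C=C1CCC[C@H]2[C@](C)(C(=O)c3cc(C(=O)OC)ccc3O)[C@@H](C)CC[C@]12C | intermediate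
19 | methyl 4-[(tert-butoxycarbonyl)oxy]-3-{[(1R,2S,4aS,8aR)-1,2,4a-trimethyl-5-methylidenedecahydronaphthalen-1-yl]carbonyl}benzoate | C=C1CCC[C@H]2[C@](C)(C(=O)c3cc(C(=O)OC)ccc3OC(=O)OC(C)(C)C)[C@@H](C)CC[C@]12C | intermediate (not isolated)
20 | methyl 4-oxo-3-{[(1S,2S,4aS,8aS)-1,2,4a-trimethyl-5-methylidenedecahydronaphthalen-1-yl]methylidene}cyclohexa-1,5-diene-1-carboxylate (ortho-quinone methide; decalin geometry unchanged) | C=C1CCC[C@H]2[C@](C)(C=C3C=C(C(=O)OC)C=CC3=O)[C@@H](C)CC[C@]12C | intermediate (not isolated)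
21 | dictyoceratin C, methyl 4-hydroxy-3-{[(1R,2S,4aS,8aS)-1,2,4a-trimethyl-5-methylidenedecahydronaphthalen-1-yl]methyl}benzoate | C=C1CCC[C@H]2[C@](C)(Cc3cc(C(=O)OC)ccc3O)[C@@H](C)CC[C@]12C | target

## Step count and risk

Total steps: 11. Longest linear sequence: 10 (steps 1–4 and 6–11, from hex-5-yn-1-ol); step 5 is a one-step branch.

**Step 9 (radical bicyclisation).** A radical may be quenched before the second ring closes, or ring A may close to the cis-fused isomer. The fallback sets out from 15 and returns at 17; it separates the two ring closures and re-initiates the second by hydrogen-atom transfer. Mn(OAc)3·2H2O (2.2 equiv) and Cu(OAc)2·H2O (1 equiv) in AcOH at 80 °C generate the same α-keto radical oxidatively from ketone 15, and ring B closes as before. The tertiary C5 radical is intercepted by divalent copper and loses a proton to give methyl 3-{[(1R,2S,6R)-1,2-dimethyl-5-methylidene-6-(pent-4-yn-1-yl)cyclohexyl]carbonyl}-4-(methoxymethoxy)benzoate F1. Any material that cyclises further under these conditions is already 17; if the acetal is lost in hot AcOH, the phenol is re-protected with MOMCl. Iron tris(acetylacetonate), Fe(C5H7O2)3 (30 mol %), with PhSiH3 in EtOH at 60 °C then adds a hydrogen atom to the only alkene left. This regenerates the C5 radical with nothing else in the molecule activated, and 6-exo-dig closure with hydrogen transfer gives 17.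

**Step 7 (asymmetric conjugate methylation).** The ortho-alkoxyaryl enone may give low enantioselectivity or 1,2-addition, and the in situ methylation may be sluggish. The fallback sets out from 8 and returns at 15, bypassing steps 6 and 7; it moves the conjugate addition to a thioester, the substrate class for which the copper/ferrocenyl-diphosphine methyl addition is most reliable. Wittig reaction of 8 with Ph3P=CHC(O)SEt gives S-ethyl (2E,6E)-6-methyldodeca-2,6-dien-11-ynethioate F2. MeMgBr, CuBr·SMe2 and the same ligand in t-BuOMe at −75 °C give S-ethyl (3S,6E)-3,6-dimethyldodec-6-en-11-ynethioate F3. Commercial methyl 4-hydroxy-3-iodobenzoate is converted with NaH/MOMCl into methyl 3-iodo-4-(methoxymethoxy)benzoate F4, and zinc dust with LiCl in THF gives methyl 3-(iodozincio)-4-(methoxymethoxy)benzoate F5. PdCl2(PPh3)2-catalysed Fukuyama coupling of F5 with F3 gives methyl 3-[(3S,6E)-3,6-dimethyldodec-6-en-11-ynoyl]-4-(methoxymethoxy)benzoate F6. LiN(SiMe3)2 then MeI in THF at −78 °C methylates its only enolisable position and returns to 15.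

**Step 11 (deoxygenation of the hindered aryl ketone).** Hydride attack on the neopentyl, ortho-substituted ketone may be so slow that the carbonate is lost before the quinone methide can form. The fallback sets out from 17 and returns at 21; it uses radical deoxygenation instead. NaBH4 in MeOH/THF at 40 °C (a long reaction time is harmless here because no carbonate is present) gives methyl 3-{hydroxy[(1R,2S,4aS,8aR)-1,2,4a-trimethyl-5-methylidenedecahydronaphthalen-1-yl]methyl}-4-(methoxymethoxy)benzoate F7. NaH, CS2 and then MeI give its O-(S-methyl dithiocarbonate) F8. Bu3SnH with 2,2'-azobis(2-methylpropionitrile) in PhMe at 100 °C (Barton–McCombie) gives methyl 4-(methoxymethoxy)-3-{[(1R,2S,4aS,8aS)-1,2,4a-trimethyl-5-methylidenedecahydronaphthalen-1-yl]methyl}benzoate F9. ZnBr2/n-PrSH as in step 10 then gives 21.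

## Further compounds

F1 | step 9 | methyl 3-{[(1R,2S,6R)-1,2-dimethyl-5-methylidene-6-(pent-4-yn-1-yl)cyclohexyl]carbonyl}-4-(methoxymethoxy)benzoate | C=C1CC[C@H](C)[C@@](C)(C(=O)c2cc(C(=O)OC)ccc2OCOC)[C@@H]1CCCC#C
F2 | step 7 | S-ethyl (2E,6E)-6-methyldodeca-2,6-dien-11-ynethioate | CCSC(=O)/C=C/CC/C(C)=C/CCCC#C
F3 | step 7 | S-ethyl (3S,6E)-3,6-dimethyldodec-6-en-11-ynethioate | CCSC(=O)C[C@@H](C)CC/C(C)=C/CCCC#C
F4 | step 7 | methyl 3-iodo-4-(methoxymethoxy)benzoate | COCOc1ccc(C(=O)OC)cc1I
F5 | step 7 | methyl 3-(iodozincio)-4-(methoxymethoxy)benzoate | COCOc1ccc(C(=O)OC)cc1[Zn]I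
F6 | step 7 | methyl 3-[(3S,6E)-3,6-dimethyldodec-6-en-11-ynoyl]-4-(methoxymethoxy)benzoate | COCOc1ccc(C(=O)OC)cc1C(=O)C[C@@H](C)CC/C(C)=C/CCCC#C
F7 | step 11 | methyl 3-{hydroxy[(1R,2S,4aS,8aR)-1,2,4a-trimethyl-5-methylidenedecahydronaphthalen-1-yl]methyl}-4-(methoxymethoxy)benzoate (carbinol epimers) | C=C1CCC[C@H]2[C@](C)(C(O)c3cc(C(=O)OC)ccc3OCOC)[C@@H](C)CC[C@]12C
F8 | step 11 | methyl 4-(methoxymethoxy)-3-{[(methylsulfanyl)carbonothioyl]oxy[(1R,2S,4aS,8aR)-1,2,4a-trimethyl-5-methylidenedecahydronaphthalen-1-yl]methyl}benzoate | C=C1CCC[C@H]2[C@](C)(C(OC(=S)SC)c3cc(C(=O)OC)ccc3OCOC)[C@@H](C)CC[C@]12C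
F9 | step 11 | methyl 4-(methoxymethoxy)-3-{[(1R,2S,4aS,8aS)-1,2,4a-trimethyl-5-methylidenedecahydronaphthalen-1-yl]methyl}benzoate | C=C1CCC[C@H]2[C@](C)(Cc3cc(C(=O)OC)ccc3OCOC)[C@@H](C)CC[C@]12C
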